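Remark on the chemistry (assumption): the ligand antipode named in step 4 and the allylborane antipode in step 12 are taken to deliver the faces stated there; if either sense is reversed, the mirror-image reagent is used. TBSO = tert-butyldimethylsilyloxy, TESO = triethylsilyloxy; locants C1–C28 are those of target 64 (C1 lactone carbonyl, O27 ring oxygen).

## Analysis of the target

Compound 64 is a 28-membered macrolactone (C1–C27 plus O27) with an ethyl branch at C2, methyl groups at C14 and C26, six secondary hydroxyls (C3, C5, C9, C11, C13, C15) and an all-E pentaene from C16 to C25. The ten stereocentres are 2S, 3R, 5S, 9S, 11S, 13R, 14R, 15R, 26R, 27R. In a zigzag drawing the C2 ethyl and O3 are syn, O3/O5 anti, O9/O11 syn, O11/O13 anti, O13/O15 anti, the C14 methyl is syn to O15 and anti to O13, and the C26 methyl is syn to O27. C5 and C9 are separated by three methylenes, so neither can relay stereochemistry to the other. The pentaene is sensitive to light, acid and oxidants; the C15 carbinol is allylic to it and ionises easily; the lactone is a β-hydroxy ester with an epimerisable C2 that can eliminate or undergo retro-aldol cleavage. The difficulties are therefore absolute control at remote centres, late introduction of the polyene, and closure of a large ring without touching C2. The strategy rests on one structural feature: if O15 is closed onto C11 at the aldehyde oxidation level, C11–C15 becomes a pyran in which O13, the C14 methyl and the C16 chain are all cis. A 2,3-cis-dihydropyran-4-one of that shape is the product of an endo hetero-Diels–Alder reaction.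

## Retrosynthetic reasoning

**C1–O27.** Target 64 is traced to its hexasilyl ether 63 and this to seco acid 61. The lactone bond is the only heteroatom bond in the ring, and cutting it leaves the pentaene and all ten stereocentres in place. The forward reaction must acylate the hindered C27 hydroxyl at high dilution without epimerising C2.

**C18=C19.** Seco acid 61 comes from allyl ester 60, which is cut in the pentaene into enal 45 and hydroxy trienyl phosphonate 58. The cut is placed here because C16=C17 already exists in the cycloaddition partner 8, and because it keeps the polyene out of the route until four steps from the end. The olefination must give the E alkene and tolerate the ester.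

**C24=C25 and C26–C27.** Phosphonate 58 comes from aldehyde 52 and the symmetrical bisphosphonate 55 (made from diol 53 through dibromide 54). Aldehyde 52 comes from an auxiliary-controlled syn aldol between imide 46 and acetaldehyde 47, which sets C26 and C27 together.

**Functional-group level at C1, C9 and C11.** Enal 45 is traced through acid 42 and alcohol 40 to the dithiane carbinol 36. C1 travels as a silyl ether because an ester would not survive the carbanion used for the fragment union. C11 is kept as a masked ketone so that the C9 hydroxyl can direct its reduction and set C11 syn (diol 38).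

**C10–C11.** Carbinol 36 is cut into lithiated dithiane 35 (from dithiane 15) and terminal epoxide 34. C11 is the one carbon that leaves the pyran template at the aldehyde level, so it is the natural acyl-anion site. The epoxide delivers C9 with its configuration fixed beforehand, which matters because the C6–C8 methylene gap offers no other handle.

**Epoxide 34.** The C2–C3 bond is cut by a syn aldol between imide 29 and aldehyde 26 (sets C2, C3). The C4–C5 bond is cut by allylboration of aldehyde 21 with reagent 22 (sets C5). C9 comes from (S)-epichlorohydrin 16, joined to Grignard reagent 17 at C7–C8. Each remote centre thus has its own independent source.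

**Opening the template.** Dithiane 15 is traced through carbinol 14 to lactol 13, glycal 12, allylic alcohol 11 and pyranone 10. The ring is used twice: its half-chair directs hydride to C13, and its enol ether carbon C11 becomes the lactol carbon through which the ring opens.

**Key disconnection.** Pyranone 10 is cut across C14–C15 and O15–C11 into diene 5 and enal 8. One catalytic step then builds the ring, sets C15 absolutely and sets C14 relative to it.

**Precursors.** Diene 5 comes from enone 4, made by methylation of enone 1 with iodide 2. Enal 8 comes from cross-metathesis of allyl ether 6 with enal 7.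

## Alternatives that were turned down

**Alternative 1:** The C5–C9 spacer is cut at C6–C7 and C8–C9. In the forward sense the enol of 1,3-diketone A2 is irradiated through Pyrex under ethene A3; [2+2] addition gives an acylcyclobutanol that fragments by retro-aldol to the C1–C13 1,5-diketone A1. In its favour: the awkward three-methylene link is made from a C2 feedstock, two chiral pieces are joined by a simple diketone synthesis, and either enol tautomer leads to the same product. Against it: A1 carries two prochiral ketones (C5, C9) that must be reduced with different 1,3-relationships, which needs two separately unmasked directing hydroxyls. The β-oxygenated ketones can also eliminate or cleave under irradiation. Most important, A1 ends at C13 as a primary silyl ether, so the C13–C15 triad and the C14 methyl remain unsolved. On convergence for the saturated polyol backbone this alternative is as strong as or stronger than the chosen route. The chosen route offers instead C5 and C9 fixed by a reagent (22) and by the chiral pool (16) with no ketone differentiation, and the congested triad solved in one catalytic step.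

**Alternative 2:** The ring is cut at C2–C3. In the forward sense SmI2 (divalent samarium) reduces the O27 2-bromobutanoate of seco aldehyde A5 to a samarium enolate that adds to the C3 aldehyde, giving macrolide A4. In its favour: ring closure and two stereocentres come in one step, there is no seco-acid activation and no high-dilution acylation of the hindered C27 hydroxyl, and the C3 hydroxyl emerges free. On step count at the end game it is stronger than the chosen route. Against it: C2 and C3 would be set inside a 28-membered transition state for which no reliable model exists, so four diastereomers are possible. The C3 aldehyde has a β-silyloxy group and can eliminate, and the bromo ester must be carried through the polyene chemistry. The chosen route gives up the short end game for auxiliary control of C2/C3 at the start (step 16).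

**Alternative 3:** The ring is cut at C15–C16. In the forward sense CrCl2 (divalent chromium) with catalytic NiCl2 (divalent nickel) turns the pentaenyl iodide terminus of seco compound A7 into an alkenylchromium that adds to the C15 aldehyde, giving macrolide A6. In its favour: the conditions are mild and ester-tolerant, the sensitive C15 carbinol appears last and needs no protecting group, and the substrate bias points the right way (Felkin control from the C14 methyl and 1,3-anti induction from the C13 silyl ether reinforce each other for 15R). On these points it is as strong as the chosen route. Against it: that bias is usually modest for alkenylchromium additions and may be overridden by the ring. A pentaenyl iodide is a fragile intermediate to carry, and the aldehyde is epimerisable at C14. The chosen route sets C15 and C14 together with a catalyst in step 4, long before any polyene exists, at the price of a late desilylation at C15.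

Key step: step 4

## Route

Step 1
Reactants: 1 (E)-4-methoxybut-3-en-2-one; 2 iodomethane
Product: 4 (E)-1-methoxypent-1-en-3-one, via lithium dienolate 3 (not isolated)
Conditions: LiN(SiMe3)2, THF, −78 °C; then MeI, −78 → −20 °C
Reagents that add atoms: none
Why: Kinetic deprotonation of the vinylogous ester at its only enolisable position (the methyl group) and C-alkylation of the lithium enolate with a reactive iodide; enolate alkylation.

Step 2
Reactants: 4 (E)-1-methoxypent-1-en-3-one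
Product: 5 (1E,3Z)-1-methoxy-3-(trimethylsilyloxy)penta-1,3-diene
Conditions: Me3SiOTf, Et3N, Et2O, 0 °C
Reagents that add atoms: trimethylsilyl trifluoromethanesulfonate, C[Si](C)(C)OS(=O)(=O)C(F)(F)F
Why: Soft enolisation and O-silylation of an ethyl ketone with amine and silyl triflate should give mainly the Z enol ether (methyl cis to the silyloxy group); the 1E geometry is carried over.

Step 3
Reactants: 6 (allyloxy)(tert-butyl)dimethylsilane; 7 (E)-but-2-enal
Product: 8 (E)-4-(tert-butyldimethylsilyloxy)but-2-enal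
Conditions: second-generation Hoveyda–Grubbs catalyst RuCl2(H2IMes)(=CH-C6H4-2-O-i-Pr) (2 mol%), 7 (5 equiv), CH2Cl2, 40 °C
Reagents that add atoms: none
Why: Olefin cross-metathesis of a terminal allylic ether with an excess of an electron-poor enal; thermodynamic control should give the E enal while propene escapes.

Step 4
Reactants: 5 (1E,3Z)-1-methoxy-3-(trimethylsilyloxy)penta-1,3-diene; 8 (E)-4-(tert-butyldimethylsilyloxy)but-2-enal
Product: 10 (2R,3S)-2-[(E)-3-(TBSO)prop-1-en-1-yl]-3-methyl-2,3-dihydro-4H-pyran-4-one, via silyl enol ether cycloadduct 9 (not isolated)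
Conditions: CrCl(L) (5 mol%; trivalent chromium; L = dianion of the Schiff base from 3-(1-adamantyl)-2-hydroxy-5-methylbenzaldehyde and (1S,2R)-1-aminoindan-2-ol), 4 Å molecular sieves, t-BuOMe, −20 °C → rt; then CF3CO2H (cat.), CH2Cl2, 0 °C
Reagents that add atoms: none
Why: The chromium centre binds the aldehyde oxygen of 8 anti to the alkenyl group, and diene 5 adds across C=O in a concerted, asynchronous [4+2] cycloaddition that forms C14–C15 and O15–C11 and closes the six-membered oxacycle in one suprafacial event; acid then expels methanol and the silyl group from 9 to give enone 10. The closest known reaction is the chromium Schiff-base catalysed hetero-Diels–Alder reaction of 1-alkoxy-3-silyloxy dienes with aldehydes, of which an enal is only a new member. C15 is set by the catalyst, whose indanol pocket should expose the Si face of the carbonyl. C14 is set relative to C15 by the diene geometry and the endo mode: the 3Z methyl lies on the outside of the s-cis diene and the aldehyde substituent is endo, so the two end up cis. The step needs chemoselectivity for C=O over the conjugated C=C (no use of 8 as an oxadiene, no conjugate addition), which the oxophilic Lewis acid and the strongly nucleophilic diene terminus should secure. It also needs a cold, brief acid treatment so that C14, now alpha to the ketone, does not epimerise to the trans isomer.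

Step 5
Reactants: 10 (2R,3S)-2-[(E)-3-(TBSO)prop-1-en-1-yl]-3-methyl-2,3-dihydro-4H-pyran-4-one
Product: 11 (2R,3R,4R)-2-[(E)-3-(TBSO)prop-1-en-1-yl]-3-methyl-3,4-dihydro-2H-pyran-4-ol (all-cis)
Conditions: NaBH4, CeCl3·7H2O, MeOH, −78 → −40 °C
Reagents that add atoms: none
Why: Luche 1,2-reduction; in the half-chair the C14 methyl is pseudo-axial, so hydride should enter axially anti to it and place the new C13 hydroxyl cis to both neighbours (13R).

Step 6
Reactants: 11 (2R,3R,4R)-2-[(E)-3-(TBSO)prop-1-en-1-yl]-3-methyl-3,4-dihydro-2H-pyran-4-ol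
Product: 12 (2R,3S,4R)-4-(TBSO)-2-[(E)-3-(TBSO)prop-1-en-1-yl]-3-methyl-3,4-dihydro-2H-pyran
Conditions: t-BuMe2SiCl, imidazole, DMF, rt
Reagents that add atoms: tert-butyldimethylsilyl chloride, CC(C)(C)[Si](C)(C)Cl
Why: Standard silylation of a secondary allylic alcohol; a silyl ether at C13 is a poor leaving group and suppresses Ferrier-type allylic displacement in the next step.

Step 7
Reactants: 12 (2R,3S,4R)-4-(TBSO)-2-[(E)-3-(TBSO)prop-1-en-1-yl]-3-methyl-3,4-dihydro-2H-pyran
Product: 13 (4R,5S,6R)-4-(TBSO)-6-[(E)-3-(TBSO)prop-1-en-1-yl]-5-methyltetrahydro-2H-pyran-2-ol (anomer mixture)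
Conditions: Ph3P·HBr (5 mol%), THF/H2O (10:1), rt
Reagents that add atoms: water, O
Why: Acid-catalysed Markovnikov hydration of the enol ether (glycal to 2-deoxy lactol) through the C11 oxocarbenium ion; the mild phosphonium bromide catalyst should leave silyl ethers and the isolated alkene untouched.

Step 8
Reactants: 13 (4R,5S,6R)-4-(TBSO)-6-[(E)-3-(TBSO)prop-1-en-1-yl]-5-methyltetrahydro-2H-pyran-2-ol
Product: 14 (2E,4R,5S,6R)-1,6-bis(TBSO)-7-(1,3-dithian-2-yl)-5-methylhept-2-en-4-ol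
Conditions: HS(CH2)3SH, BF3·OEt2 (0.5 equiv), CH2Cl2, −78 → −30 °C
Reagents that add atoms: propane-1,3-dithiol, SCCCS
Why: Lewis-acid thioacetalisation of the lactol through its oxocarbenium and open hydroxy-aldehyde forms; formation of the six-membered dithiane opens the ring and frees O15 as the only hydroxyl.

Step 9
Reactants: 14 (2E,4R,5S,6R)-1,6-bis(TBSO)-7-(1,3-dithian-2-yl)-5-methylhept-2-en-4-ol
Product: 15 2-[(2R,3R,4R,5E)-2,4,7-tris(TBSO)-3-methylhept-5-en-1-yl]-1,3-dithiane
Conditions: t-BuMe2SiOTf, 2,6-lutidine, CH2Cl2, −78 → 0 °C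
Reagents that add atoms: tert-butyldimethylsilyl trifluoromethanesulfonate, CC(C)(C)[Si](C)(C)OS(=O)(=O)C(F)(F)F
Why: Silyl triflate silylation of the hindered allylic alcohol; no acidic or electrophilic site remains for the carbanion chemistry of step 20.

Step 10
Reactants: 16 (S)-epichlorohydrin; 17 but-3-enylmagnesium bromide
Product: 19 (S)-2-(pent-4-en-1-yl)oxirane, via chlorohydrin 18 (not isolated)
Conditions: CuI (10 mol%; monovalent copper), THF, −40 → 0 °C; then powdered NaOH, Et2O, rt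
Reagents that add atoms: none
Why: Copper-catalysed Grignard opening at the epoxide CH2 of epichlorohydrin, then base closure of the chlorohydrin; the stereocentre is never touched, so the S configuration (future C9) is carried over.

Step 11
Reactants: 19 (S)-2-(pent-4-en-1-yl)oxirane
Product: 21 4-[(2S)-oxiran-2-yl]butanal, via secondary ozonide 20 (not isolated)
Conditions: O3, CH2Cl2, −78 °C; then PPh3, −78 °C → rt
Reagents that add atoms: ozone, [O-][O+]=O
Why: Ozonolysis with reductive work-up; epoxides are inert to ozone and to the phosphine.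

Step 12
Reactants: 21 4-[(2S)-oxiran-2-yl]butanal; 22 (+)-B-allyldiisopinocampheylborane
Product: 23 (4S)-7-[(2S)-oxiran-2-yl]hept-1-en-4-ol
Conditions: Et2O, −78 °C; then NaBO3·4H2O, THF/H2O, rt
Reagents that add atoms: none
Why: Brown allylboration through a chair six-membered transition state; the reagent derived from (−)-α-pinene should add to the aldehyde face that gives the S carbinol (C5), independent of the remote epoxide. The hydroxy epoxide is kept acid-free and silylated at once to prevent 6-exo cyclisation.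

Step 13
Reactants: 23 (4S)-7-[(2S)-oxiran-2-yl]hept-1-en-4-ol
Product: 24 (2S)-2-[(4S)-4-(TBSO)hept-6-en-1-yl]oxirane
Conditions: t-BuMe2SiCl, imidazole, DMF, rt
Reagents that add atoms: tert-butyldimethylsilyl chloride, CC(C)(C)[Si](C)(C)Cl
Why: Neutral silylation of a secondary alcohol; the epoxide is stable to imidazole.

Step 14
Reactants: 24 (2S)-2-[(4S)-4-(TBSO)hept-6-en-1-yl]oxirane
Product: 26 (3S)-3-(TBSO)-6-[(2S)-oxiran-2-yl]hexanal, via secondary ozonide 25 (not isolated)
Conditions: O3, CH2Cl2, −78 °C; then PPh3, −78 °C → rt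
Reagents that add atoms: ozone, [O-][O+]=O
Why: Ozonolysis of the terminal alkene with reductive work-up; the β-silyloxy aldehyde is used without delay to avoid elimination.

Step 15
Reactants: 27 (S)-4-benzyloxazolidin-2-one; 28 butanoyl chloride
Product: 29 (S)-4-benzyl-3-butanoyloxazolidin-2-one
Conditions: Et3N, DMAP (cat.), CH2Cl2, 0 °C → rt
Reagents that add atoms: none
Why: N-acylation of the oxazolidinone by the acid chloride under amine and acyl-transfer catalysis.

Step 16
Reactants: 29 (S)-4-benzyl-3-butanoyloxazolidin-2-one; 26 (3S)-3-(TBSO)-6-[(2S)-oxiran-2-yl]hexanal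
Product: 31 (4S)-4-benzyl-3-{(2S,3R,5S)-5-(TBSO)-2-ethyl-3-hydroxy-8-[(2S)-oxiran-2-yl]octanoyl}oxazolidin-2-one, via Z boron enolate 30 (not isolated)
Conditions: n-Bu2BOTf, Et3N, CH2Cl2, −78 → 0 °C; then 26, −78 → 0 °C; pH 7 buffer, MeOH, H2O2, 0 °C
Reagents that add atoms: none
Why: Evans syn aldol: the Z boron enolate reacts through a Zimmerman–Traxler chair in which the auxiliary shields one enolate face, giving 2S,3R under reagent control over the β-silyloxy centre. The boron triflate is consumed in enolisation before the epoxy aldehyde is added.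

Step 17
Reactants: 31 (4S)-4-benzyl-3-{(2S,3R,5S)-5-(TBSO)-2-ethyl-3-hydroxy-8-[(2S)-oxiran-2-yl]octanoyl}oxazolidin-2-one
Product: 32 (4S)-4-benzyl-3-{(2S,3R,5S)-3,5-bis(TBSO)-2-ethyl-8-[(2S)-oxiran-2-yl]octanoyl}oxazolidin-2-one
Conditions: t-BuMe2SiOTf, 2,6-lutidine, CH2Cl2, −78 °C, cold quench
Reagents that add atoms: tert-butyldimethylsilyl trifluoromethanesulfonate, CC(C)(C)[Si](C)(C)OS(=O)(=O)C(F)(F)F
Why: Silylation of the aldol hydroxyl; at −78 °C with base present the hydroxyl should react far faster than the epoxide is activated.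

Step 18
Reactants: 32 (4S)-4-benzyl-3-{(2S,3R,5S)-3,5-bis(TBSO)-2-ethyl-8-[(2S)-oxiran-2-yl]octanoyl}oxazolidin-2-one
Product: 33 (2R,3R,5S)-3,5-bis(TBSO)-2-ethyl-8-[(2S)-oxiran-2-yl]octan-1-ol
Conditions: LiBH4, MeOH (1 equiv), Et2O, 0 °C
Reagents that add atoms: none
Why: Reductive removal of the auxiliary; the exocyclic imide carbonyl is reduced selectively and a terminal epoxide reacts only slowly with LiBH4 at 0 °C.

Step 19
Reactants: 33 (2R,3R,5S)-3,5-bis(TBSO)-2-ethyl-8-[(2S)-oxiran-2-yl]octan-1-ol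
Product: 34 (2S)-2-[(4S,6R,7R)-4,6-bis(TBSO)-7-ethyl-8-(TESO)octyl]oxirane
Conditions: Et3SiCl, imidazole, CH2Cl2, 0 °C
Reagents that add atoms: chlorotriethylsilane, CC[Si](Cl)(CC)CC
Why: A primary triethylsilyl ether is inert to the carbanion of step 20 and can later be removed in the presence of all TBS ethers.

Step 20
Reactants: 15 2-[(2R,3R,4R,5E)-2,4,7-tris(TBSO)-3-methylhept-5-en-1-yl]-1,3-dithiane; 34 (2S)-2-[(4S,6R,7R)-4,6-bis(TBSO)-7-ethyl-8-(TESO)octyl]oxirane
Product: 36 (2R,3R,5S,9S)-3,5-bis(TBSO)-2-ethyl-10-{2-[(2R,3R,4R,5E)-2,4,7-tris(TBSO)-3-methylhept-5-en-1-yl]-1,3-dithian-2-yl}-1-(TESO)decan-9-ol, via lithiated dithiane 35 (not isolated)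
Conditions: 15, t-BuLi, THF/HMPA (9:1), −78 °C, 10 min; then 34, −78 → −30 °C; aq NH4Cl
Reagents that add atoms: none
Why: Corey–Seebach dithiane alkylation with an epoxide: the C11 acyl-anion equivalent opens the terminal epoxide at C10 by SN2, so C9 keeps its configuration and appears as the free hydroxyl; neither partner has an electrophilic carbonyl.

Step 21
Reactants: 36 (2R,3R,5S,9S)-3,5-bis(TBSO)-2-ethyl-10-{2-[(2R,3R,4R,5E)-2,4,7-tris(TBSO)-3-methylhept-5-en-1-yl]-1,3-dithian-2-yl}-1-(TESO)decan-9-ol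
Product: 37 (2R,3R,5S,9S,13R,14R,15R,16E)-3,5,13,15,18-pentakis(TBSO)-2-ethyl-9-hydroxy-14-methyl-1-(TESO)octadec-16-en-11-one
Conditions: MeI, CaCO3, MeCN/H2O (9:1), 40 °C
Reagents that add atoms: water, O
Why: S-alkylative hydrolysis of the dithiane under buffered, non-acidic conditions should release the β-hydroxy ketone without touching silyl ethers or the alkene.

Step 22
Reactants: 37 (2R,3R,5S,9S,13R,14R,15R,16E)-3,5,13,15,18-pentakis(TBSO)-2-ethyl-9-hydroxy-14-methyl-1-(TESO)octadec-16-en-11-one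
Product: 38 (2R,3R,5S,9S,11S,13R,14R,15R,16E)-3,5,13,15,18-pentakis(TBSO)-2-ethyl-14-methyl-1-(TESO)octadec-16-ene-9,11-diol
Conditions: Et2BOMe, THF/MeOH (4:1), −78 °C; NaBH4, −78 °C; then pH 7 buffer, MeOH, H2O2, 0 °C
Reagents that add atoms: none
Why: Narasaka–Prasad reduction: the diethylboron chelate of the β-hydroxy ketone is attacked axially by external hydride, giving the 9,11-syn diol (11S); O13 is silylated and cannot compete as a director.

Step 23
Reactants: 38 (2R,3R,5S,9S,11S,13R,14R,15R,16E)-3,5,13,15,18-pentakis(TBSO)-2-ethyl-14-methyl-1-(TESO)octadec-16-ene-9,11-diol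
Product: 39 (2R,3R,5S,9S,11S,13R,14R,15R,16E)-3,5,9,11,13,15,18-heptakis(TBSO)-2-ethyl-14-methyl-1-(TESO)octadec-16-ene
Conditions: t-BuMe2SiOTf, 2,6-lutidine, CH2Cl2, −78 → 0 °C
Reagents that add atoms: tert-butyldimethylsilyl trifluoromethanesulfonate, CC(C)(C)[Si](C)(C)OS(=O)(=O)C(F)(F)F
Why: Exhaustive silylation of the syn 1,3-diol with the reactive triflate.

Step 24
Reactants: 39 (2R,3R,5S,9S,11S,13R,14R,15R,16E)-3,5,9,11,13,15,18-heptakis(TBSO)-2-ethyl-14-methyl-1-(TESO)octadec-16-ene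
Product: 40 (2R,3R,5S,9S,11S,13R,14R,15R,16E)-3,5,9,11,13,15,18-heptakis(TBSO)-2-ethyl-14-methyloctadec-16-en-1-ol
Conditions: PPTS (0.2 equiv), MeOH/CH2Cl2 (1:1), 0 °C
Reagents that add atoms: none
Why: Acid methanolysis cleaves a primary triethylsilyl ether much faster than primary or secondary TBS ethers, so only C1 is unmasked.

Step 25
Reactants: 40 (2R,3R,5S,9S,11S,13R,14R,15R,16E)-3,5,9,11,13,15,18-heptakis(TBSO)-2-ethyl-14-methyloctadec-16-en-1-ol
Product: 42 (2S,3R,5S,9S,11S,13R,14R,15R,16E)-3,5,9,11,13,15,18-heptakis(TBSO)-2-ethyl-14-methyloctadec-16-enoic acid, via aldehyde 41 (not isolated)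
Conditions: TEMPO (0.2 equiv), PhI(OAc)2 (2.5 equiv), MeCN/CH2Cl2/H2O, rt
Reagents that add atoms: water, O
Why: Oxoammonium oxidation of the primary alcohol to the aldehyde, whose hydrate is oxidised on to the acid in the aqueous medium; the conditions are weakly acidic, so C2 should not epimerise, and the isolated alkene is not attacked.

Step 26
Reactants: 42 (2S,3R,5S,9S,11S,13R,14R,15R,16E)-3,5,9,11,13,15,18-heptakis(TBSO)-2-ethyl-14-methyloctadec-16-enoic acid
Product: 43 allyl (2S,3R,5S,9S,11S,13R,14R,15R,16E)-3,5,9,11,13,15,18-heptakis(TBSO)-2-ethyl-14-methyloctadec-16-enoate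
Conditions: allyl bromide, K2CO3, DMF, 0 °C → rt
Reagents that add atoms: allyl bromide, C=CCBr
Why: O-alkylation of the carboxylate; the allyl ester masks the acid during the olefination and is removable later under neutral conditions.

Step 27
Reactants: 43 allyl (2S,3R,5S,9S,11S,13R,14R,15R,16E)-3,5,9,11,13,15,18-heptakis(TBSO)-2-ethyl-14-methyloctadec-16-enoate
Product: 44 allyl (2S,3R,5S,9S,11S,13R,14R,15R,16E)-3,5,9,11,13,15-hexakis(TBSO)-2-ethyl-18-hydroxy-14-methyloctadec-16-enoate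
Conditions: HF·pyridine, pyridine, THF, 0 °C
Reagents that add atoms: none
Why: Buffered HF·pyridine removes the single primary (allylic) TBS ether selectively over the six secondary ones.

Step 28
Reactants: 44 allyl (2S,3R,5S,9S,11S,13R,14R,15R,16E)-3,5,9,11,13,15-hexakis(TBSO)-2-ethyl-18-hydroxy-14-methyloctadec-16-enoate
Product: 45 allyl (2S,3R,5S,9S,11S,13R,14R,15R,16E)-3,5,9,11,13,15-hexakis(TBSO)-2-ethyl-14-methyl-18-oxooctadec-16-enoate
Conditions: MnO2 (20 equiv), CH2Cl2, rt
Reagents that add atoms: none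
Why: MnO2 oxidises allylic alcohols selectively under neutral conditions; the E geometry is retained.

Step 29
Reactants: 46 (S)-4-benzyl-3-propanoyloxazolidin-2-one; 47 acetaldehyde
Product: 49 (4S)-4-benzyl-3-[(2S,3R)-3-hydroxy-2-methylbutanoyl]oxazolidin-2-one, via Z boron enolate 48 (not isolated)
Conditions: n-Bu2BOTf, Et3N, CH2Cl2, −78 → 0 °C; then 47 (excess), −78 → 0 °C; pH 7 buffer, MeOH, H2O2, 0 °C
Reagents that add atoms: none
Why: Evans syn aldol through the chair transition state of the Z boron enolate; the auxiliary sets both new centres, which become C26 and C27.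

Step 30
Reactants: 49 (4S)-4-benzyl-3-[(2S,3R)-3-hydroxy-2-methylbutanoyl]oxazolidin-2-one
Product: 50 (2S,3R)-3-hydroxy-N-methoxy-N,2-dimethylbutanamide
Conditions: MeNH(OMe)·HCl, AlMe3, CH2Cl2, −20 → 0 °C
Reagents that add atoms: N,O-dimethylhydroxylamine hydrochloride, CNOC.Cl
Why: Aluminium amide transamination of the β-hydroxy imide to the Weinreb amide, assisted by the free hydroxyl; the auxiliary is recovered.

Step 31
Reactants: 50 (2S,3R)-3-hydroxy-N-methoxy-N,2-dimethylbutanamide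
Product: 51 (2S,3R)-N-methoxy-N,2-dimethyl-3-(TESO)butanamide
Conditions: Et3SiCl, imidazole, CH2Cl2, 0 °C → rt
Reagents that add atoms: chlorotriethylsilane, CC[Si](Cl)(CC)CC
Why: Silylation prevents retro-aldol cleavage of the aldehyde made next; the triethylsilyl group can be removed later from an acid-sensitive triene.

Step 32
Reactants: 51 (2S,3R)-N-methoxy-N,2-dimethyl-3-(TESO)butanamide
Product: 52 (2S,3R)-2-methyl-3-(TESO)butanal
Conditions: i-Bu2AlH, THF, −78 °C; aqueous potassium sodium tartrate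
Reagents that add atoms: none
Why: Weinreb amide reduction stops at the aldehyde because the chelated tetrahedral intermediate survives until work-up; the α-stereocentre is not epimerised at low temperature.

Step 33
Reactants: 53 hexa-1,5-diene-3,4-diol
Product: 54 (2E,4E)-1,6-dibromohexa-2,4-diene
Conditions: PBr3, Et2O, 0 °C → rt
Reagents that add atoms: phosphorus tribromide, BrP(Br)Br
Why: Double allylic substitution with transposition turns the bis-allylic diol into the conjugated primary dibromide; the E,E diene is the thermodynamic and crystalline product.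

Step 34
Reactants: 54 (2E,4E)-1,6-dibromohexa-2,4-diene
Product: 55 tetraethyl [(2E,4E)-hexa-2,4-diene-1,6-diyl]bis(phosphonate)
Conditions: P(OEt)3, neat, 120 °C
Reagents that add atoms: triethyl phosphite, CCOP(OCC)OCC
Why: Michaelis–Arbuzov reaction of a reactive allylic dibromide at both ends.

Step 35
Reactants: 52 (2S,3R)-2-methyl-3-(TESO)butanal; 55 tetraethyl [(2E,4E)-hexa-2,4-diene-1,6-diyl]bis(phosphonate)
Product: 57 diethyl [(2E,4E,6E,8R,9R)-8-methyl-9-(TESO)deca-2,4,6-trien-1-yl]phosphonate, via lithiated bisphosphonate 56 (not isolated)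
Conditions: 55 (3 equiv), LiN(SiMe3)2 (1.1 equiv to 52), THF, −78 °C; then 52, −78 → 0 °C
Reagents that add atoms: none
Why: Horner–Wadsworth–Emmons mono-olefination; the excess of symmetrical bisphosphonate should keep the reaction at one end, and the dienyl-stabilised anion should give the E alkene (C24=C25).

Step 36
Reactants: 57 diethyl [(2E,4E,6E,8R,9R)-8-methyl-9-(TESO)deca-2,4,6-trien-1-yl]phosphonate
Product: 58 diethyl [(2E,4E,6E,8R,9R)-9-hydroxy-8-methyldeca-2,4,6-trien-1-yl]phosphonate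
Conditions: PPTS, MeOH, 0 °C → rt, dark
Reagents that add atoms: none
Why: Mild acid methanolysis of a secondary triethylsilyl ether; the hydroxyl is homoallylic to the triene and does not ionise.

Step 37
Reactants: 45 allyl (2S,3R,5S,9S,11S,13R,14R,15R,16E)-3,5,9,11,13,15-hexakis(TBSO)-2-ethyl-14-methyl-18-oxooctadec-16-enoate; 58 diethyl [(2E,4E,6E,8R,9R)-9-hydroxy-8-methyldeca-2,4,6-trien-1-yl]phosphonate
Product: 60 allyl (2S,3R,5S,9S,11S,13R,14R,15R,16E,18E,20E,22E,24E,26R,27R)-3,5,9,11,13,15-hexakis(TBSO)-2-ethyl-27-hydroxy-14,26-dimethyloctacosa-16,18,20,22,24-pentaenoate, via dilithiated phosphonate 59 (not isolated)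
Conditions: 58 (1.5 equiv), LiN(SiMe3)2 (3.1 equiv), THF, −78 °C; then 45, −78 → −20 °C, dark; aq NH4Cl
Reagents that add atoms: none
Why: Horner–Wadsworth–Emmons olefination of the enal by the trienyl phosphonate carbanion, with the C27 lithium alkoxide as a spectator; the conjugated carbanion should favour the E alkene at C18=C19, and at low temperature it should add to the aldehyde much faster than it deprotonates C2 of the hindered ester.

Step 38
Reactants: 60 allyl (2S,3R,5S,9S,11S,13R,14R,15R,16E,18E,20E,22E,24E,26R,27R)-3,5,9,11,13,15-hexakis(TBSO)-2-ethyl-27-hydroxy-14,26-dimethyloctacosa-16,18,20,22,24-pentaenoate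
Product: 61 (2S,3R,5S,9S,11S,13R,14R,15R,16E,18E,20E,22E,24E,26R,27R)-3,5,9,11,13,15-hexakis(TBSO)-2-ethyl-27-hydroxy-14,26-dimethyloctacosa-16,18,20,22,24-pentaenoic acid
Conditions: Pd(PPh3)4 (5 mol%; zerovalent palladium), morpholine, THF, rt, dark
Reagents that add atoms: none
Why: Tsuji–Trost deallylation: palladium ionises only the allyl ester and the amine traps the allyl unit; silyl ethers are not leaving groups, so the polyene end is not touched.

Step 39
Reactants: 61 (2S,3R,5S,9S,11S,13R,14R,15R,16E,18E,20E,22E,24E,26R,27R)-3,5,9,11,13,15-hexakis(TBSO)-2-ethyl-27-hydroxy-14,26-dimethyloctacosa-16,18,20,22,24-pentaenoic acid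
Product: 63 3,5,9,11,13,15-hexakis-O-(tert-butyldimethylsilyl) derivative of 64 (28-membered lactone), via mixed anhydride 62 (not isolated)
Conditions: 2,4,6-Cl3C6H2COCl, Et3N, THF, rt; then slow addition to DMAP, toluene (0.5 mM), 40 °C, dark
Reagents that add atoms: none
Why: Yamaguchi macrolactonisation: the mixed anhydride is attacked by DMAP and the acylpyridinium is trapped by the C27 hydroxyl under high dilution; the rigid pentaene and the silyl-stiffened polyol chain should favour cyclisation over oligomerisation.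

Step 40
Reactants: 63 3,5,9,11,13,15-hexakis-O-(tert-butyldimethylsilyl) derivative of 64
Product: 64 (3S,4R,6S,10S,12S,14R,15R,16R,17E,19E,21E,23E,25E,27R,28R)-3-ethyl-4,6,10,12,14,16-hexahydroxy-15,27,28-trimethyl-1-oxacyclooctacosa-17,19,21,23,25-pentaen-2-one (target; 2S,3R,5S,9S,11S,13R,14R,15R,26R,27R in chain numbering)
Conditions: HF·pyridine, pyridine, THF, 0 °C → rt, dark
Reagents that add atoms: none
Why: Global desilylation with buffered HF·pyridine, as used for polyene macrolides; the buffer should keep the medium too weakly acidic to ionise the C15 carbinol or open the lactone.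

## Compound list

1 | (E)-4-methoxybut-3-en-2-one | CO/C=C/C(C)=O | starting material
2 | iodomethane | CI | starting material
3 | lithium (3E)-4-methoxybuta-1,3-dien-2-olate | [Li]OC(=C)/C=C/OC | intermediate
4 | (E)-1-methoxypent-1-en-3-one | CO/C=C/C(=O)CC | intermediate
5 | (1E,3Z)-1-methoxy-3-(trimethylsilyloxy)penta-1,3-diene | CO/C=C/C(O[Si](C)(C)C)=C/C | intermediate
6 | (allyloxy)(tert-butyl)dimethylsilane | C=CCO[Si](C)(C)C(C)(C)C | starting material
7 | (E)-but-2-enal | C/C=C/C=O | starting material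
8 | (E)-4-(tert-butyldimethylsilyloxy)but-2-enal | O=C/C=C/CO[Si](C)(C)C(C)(C)C | intermediate
9 | (2R,3S,6R)-2-[(E)-3-(TBSO)prop-1-en-1-yl]-6-methoxy-3-methyl-4-(trimethylsilyloxy)-3,6-dihydro-2H-pyran | CO[C@H]1C=C(O[Si](C)(C)C)[C@@H](C)[C@@H](/C=C/CO[Si](C)(C)C(C)(C)C)O1 | intermediate
10 | (2R,3S)-2-[(E)-3-(TBSO)prop-1-en-1-yl]-3-methyl-2,3-dihydro-4H-pyran-4-one | C[C@H]1[C@@H](/C=C/CO[Si](C)(C)C(C)(C)C)OC=CC1=O | intermediate
11 | (2R,3R,4R)-2-[(E)-3-(TBSO)prop-1-en-1-yl]-3-methyl-3,4-dihydro-2H-pyran-4-ol | C[C@H]1[C@@H](/C=C/CO[Si](C)(C)C(C)(C)C)OC=C[C@H]1O | intermediate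
12 | (2R,3S,4R)-4-(TBSO)-2-[(E)-3-(TBSO)prop-1-en-1-yl]-3-methyl-3,4-dihydro-2H-pyran | C[C@H]1[C@@H](/C=C/CO[Si](C)(C)C(C)(C)C)OC=C[C@H]1O[Si](C)(C)C(C)(C)C | intermediate
13 | (4R,5S,6R)-4-(TBSO)-6-[(E)-3-(TBSO)prop-1-en-1-yl]-5-methyltetrahydro-2H-pyran-2-ol | C[C@H]1[C@@H](/C=C/CO[Si](C)(C)C(C)(C)C)OC(O)C[C@H]1O[Si](C)(C)C(C)(C)C | intermediate
14 | (2E,4R,5S,6R)-1,6-bis(TBSO)-7-(1,3-dithian-2-yl)-5-methylhept-2-en-4-ol | C1CSC(SC1)C[C@@H](O[Si](C)(C)C(C)(C)C)[C@@H](C)[C@H](O)/C=C/CO[Si](C)(C)C(C)(C)C | intermediate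
15 | 2-[(2R,3R,4R,5E)-2,4,7-tris(TBSO)-3-methylhept-5-en-1-yl]-1,3-dithiane | C1CSC(SC1)C[C@@H](O[Si](C)(C)C(C)(C)C)[C@@H](C)[C@H](O[Si](C)(C)C(C)(C)C)/C=C/CO[Si](C)(C)C(C)(C)C | intermediate
16 | (S)-epichlorohydrin | ClC[C@@H]1CO1 | starting material
17 | but-3-enylmagnesium bromide | C=CCC[Mg]Br | starting material
18 | (S)-1-chlorohept-6-en-2-ol | C=CCCC[C@H](O)CCl | intermediate
19 | (S)-2-(pent-4-en-1-yl)oxirane | C=CCCC[C@H]1CO1 | intermediate
20 | 3-{3-[(2S)-oxiran-2-yl]propyl}-1,2,4-trioxolane | C1OC(CCC[C@H]2CO2)OO1 | intermediate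
21 | 4-[(2S)-oxiran-2-yl]butanal | O=CCCC[C@H]1CO1 | intermediate
22 | (+)-B-allyldiisopinocampheylborane | C=CCB([C@H]1C[C@H]2C[C@@H]([C@@H]1C)C2(C)C)[C@H]1C[C@H]2C[C@@H]([C@@H]1C)C2(C)C | starting material
23 | (4S)-7-[(2S)-oxiran-2-yl]hept-1-en-4-ol | C=CC[C@@H](O)CCC[C@H]1CO1 | intermediate
24 | (2S)-2-[(4S)-4-(TBSO)hept-6-en-1-yl]oxirane | C=CC[C@@H](O[Si](C)(C)C(C)(C)C)CCC[C@H]1CO1 | intermediate
25 | 3-{(2S)-2-(TBSO)-5-[(2S)-oxiran-2-yl]pentyl}-1,2,4-trioxolane | C1OC(C[C@@H](O[Si](C)(C)C(C)(C)C)CCC[C@H]2CO2)OO1 | intermediate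
26 | (3S)-3-(TBSO)-6-[(2S)-oxiran-2-yl]hexanal | O=CC[C@@H](O[Si](C)(C)C(C)(C)C)CCC[C@H]1CO1 | intermediate
27 | (S)-4-benzyloxazolidin-2-one | O=C1N[C@@H](Cc2ccccc2)CO1 | starting material
28 | butanoyl chloride | CCCC(Cl)=O | starting material
29 | (S)-4-benzyl-3-butanoyloxazolidin-2-one | CCCC(=O)N1[C@@H](Cc2ccccc2)COC1=O | intermediate
30 | dibutylboron Z enolate of 29 | CC/C=C(\OB(CCCC)CCCC)N1[C@@H](Cc2ccccc2)COC1=O | intermediate
31 | (4S)-4-benzyl-3-{(2S,3R,5S)-5-(TBSO)-2-ethyl-3-hydroxy-8-[(2S)-oxiran-2-yl]octanoyl}oxazolidin-2-one | O=C(N1[C@@H](Cc2ccccc2)COC1=O)[C@@H](CC)[C@H](O)C[C@@H](O[Si](C)(C)C(C)(C)C)CCC[C@H]1CO1 | intermediate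
32 | (4S)-4-benzyl-3-{(2S,3R,5S)-3,5-bis(TBSO)-2-ethyl-8-[(2S)-oxiran-2-yl]octanoyl}oxazolidin-2-one | O=C(N1[C@@H](Cc2ccccc2)COC1=O)[C@@H](CC)[C@H](O[Si](C)(C)C(C)(C)C)C[C@@H](O[Si](C)(C)C(C)(C)C)CCC[C@H]1CO1 | intermediate
33 | (2R,3R,5S)-3,5-bis(TBSO)-2-ethyl-8-[(2S)-oxiran-2-yl]octan-1-ol | OC[C@@H](CC)[C@H](O[Si](C)(C)C(C)(C)C)C[C@@H](O[Si](C)(C)C(C)(C)C)CCC[C@H]1CO1 | intermediate
34 | (2S)-2-[(4S,6R,7R)-4,6-bis(TBSO)-7-ethyl-8-(TESO)octyl]oxirane | CC[Si](CC)(CC)OC[C@@H](CC)[C@H](O[Si](C)(C)C(C)(C)C)C[C@@H](O[Si](C)(C)C(C)(C)C)CCC[C@H]1CO1 | intermediate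
35 | 2-lithio derivative of 15 | [Li]C1(SCCCS1)C[C@@H](O[Si](C)(C)C(C)(C)C)[C@@H](C)[C@H](O[Si](C)(C)C(C)(C)C)/C=C/CO[Si](C)(C)C(C)(C)C | intermediate
36 | (2R,3R,5S,9S)-3,5-bis(TBSO)-2-ethyl-10-{2-[(2R,3R,4R,5E)-2,4,7-tris(TBSO)-3-methylhept-5-en-1-yl]-1,3-dithian-2-yl}-1-(TESO)decan-9-ol | CC[Si](CC)(CC)OC[C@@H](CC)[C@H](O[Si](C)(C)C(C)(C)C)C[C@@H](O[Si](C)(C)C(C)(C)C)CCC[C@H](O)CC1(SCCCS1)C[C@@H](O[Si](C)(C)C(C)(C)C)[C@@H](C)[C@H](O[Si](C)(C)C(C)(C)C)/C=C/CO[Si](C)(C)C(C)(C)C | intermediate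
37 | (2R,3R,5S,9S,13R,14R,15R,16E)-3,5,13,15,18-pentakis(TBSO)-2-ethyl-9-hydroxy-14-methyl-1-(TESO)octadec-16-en-11-one | CC[Si](CC)(CC)OC[C@@H](CC)[C@H](O[Si](C)(C)C(C)(C)C)C[C@@H](O[Si](C)(C)C(C)(C)C)CCC[C@H](O)CC(=O)C[C@@H](O[Si](C)(C)C(C)(C)C)[C@@H](C)[C@H](O[Si](C)(C)C(C)(C)C)/C=C/CO[Si](C)(C)C(C)(C)C | intermediate
38 | (2R,3R,5S,9S,11S,13R,14R,15R,16E)-3,5,13,15,18-pentakis(TBSO)-2-ethyl-14-methyl-1-(TESO)octadec-16-ene-9,11-diol | CC[Si](CC)(CC)OC[C@@H](CC)[C@H](O[Si](C)(C)C(C)(C)C)C[C@@H](O[Si](C)(C)C(C)(C)C)CCC[C@H](O)C[C@H](O)C[C@@H](O[Si](C)(C)C(C)(C)C)[C@@H](C)[C@H](O[Si](C)(C)C(C)(C)C)/C=C/CO[Si](C)(C)C(C)(C)C | intermediate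
39 | (2R,3R,5S,9S,11S,13R,14R,15R,16E)-3,5,9,11,13,15,18-heptakis(TBSO)-2-ethyl-14-methyl-1-(TESO)octadec-16-ene | CC[Si](CC)(CC)OC[C@@H](CC)[C@H](O[Si](C)(C)C(C)(C)C)C[C@@H](O[Si](C)(C)C(C)(C)C)CCC[C@H](O[Si](C)(C)C(C)(C)C)C[C@H](O[Si](C)(C)C(C)(C)C)C[C@@H](O[Si](C)(C)C(C)(C)C)[C@@H](C)[C@H](O[Si](C)(C)C(C)(C)C)/C=C/CO[Si](C)(C)C(C)(C)C | intermediate
40 | (2R,3R,5S,9S,11S,13R,14R,15R,16E)-3,5,9,11,13,15,18-heptakis(TBSO)-2-ethyl-14-methyloctadec-16-en-1-ol | OC[C@@H](CC)[C@H](O[Si](C)(C)C(C)(C)C)C[C@@H](O[Si](C)(C)C(C)(C)C)CCC[C@H](O[Si](C)(C)C(C)(C)C)C[C@H](O[Si](C)(C)C(C)(C)C)C[C@@H](O[Si](C)(C)C(C)(C)C)[C@@H](C)[C@H](O[Si](C)(C)C(C)(C)C)/C=C/CO[Si](C)(C)C(C)(C)C | intermediate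
41 | (2S,3R,5S,9S,11S,13R,14R,15R,16E)-3,5,9,11,13,15,18-heptakis(TBSO)-2-ethyl-14-methyloctadec-16-enal | O=C[C@@H](CC)[C@H](O[Si](C)(C)C(C)(C)C)C[C@@H](O[Si](C)(C)C(C)(C)C)CCC[C@H](O[Si](C)(C)C(C)(C)C)C[C@H](O[Si](C)(C)C(C)(C)C)C[C@@H](O[Si](C)(C)C(C)(C)C)[C@@H](C)[C@H](O[Si](C)(C)C(C)(C)C)/C=C/CO[Si](C)(C)C(C)(C)C | intermediate
42 | (2S,3R,5S,9S,11S,13R,14R,15R,16E)-3,5,9,11,13,15,18-heptakis(TBSO)-2-ethyl-14-methyloctadec-16-enoic acid | OC(=O)[C@@H](CC)[C@H](O[Si](C)(C)C(C)(C)C)C[C@@H](O[Si](C)(C)C(C)(C)C)CCC[C@H](O[Si](C)(C)C(C)(C)C)C[C@H](O[Si](C)(C)C(C)(C)C)C[C@@H](O[Si](C)(C)C(C)(C)C)[C@@H](C)[C@H](O[Si](C)(C)C(C)(C)C)/C=C/CO[Si](C)(C)C(C)(C)C | intermediate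
43 | allyl ester of 42 | C=CCOC(=O)[C@@H](CC)[C@H](O[Si](C)(C)C(C)(C)C)C[C@@H](O[Si](C)(C)C(C)(C)C)CCC[C@H](O[Si](C)(C)C(C)(C)C)C[C@H](O[Si](C)(C)C(C)(C)C)C[C@@H](O[Si](C)(C)C(C)(C)C)[C@@H](C)[C@H](O[Si](C)(C)C(C)(C)C)/C=C/CO[Si](C)(C)C(C)(C)C | intermediate
44 | allyl (2S,3R,5S,9S,11S,13R,14R,15R,16E)-3,5,9,11,13,15-hexakis(TBSO)-2-ethyl-18-hydroxy-14-methyloctadec-16-enoate | C=CCOC(=O)[C@@H](CC)[C@H](O[Si](C)(C)C(C)(C)C)C[C@@H](O[Si](C)(C)C(C)(C)C)CCC[C@H](O[Si](C)(C)C(C)(C)C)C[C@H](O[Si](C)(C)C(C)(C)C)C[C@@H](O[Si](C)(C)C(C)(C)C)[C@@H](C)[C@H](O[Si](C)(C)C(C)(C)C)/C=C/CO | intermediate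
45 | allyl (2S,3R,5S,9S,11S,13R,14R,15R,16E)-3,5,9,11,13,15-hexakis(TBSO)-2-ethyl-14-methyl-18-oxooctadec-16-enoate | C=CCOC(=O)[C@@H](CC)[C@H](O[Si](C)(C)C(C)(C)C)C[C@@H](O[Si](C)(C)C(C)(C)C)CCC[C@H](O[Si](C)(C)C(C)(C)C)C[C@H](O[Si](C)(C)C(C)(C)C)C[C@@H](O[Si](C)(C)C(C)(C)C)[C@@H](C)[C@H](O[Si](C)(C)C(C)(C)C)/C=C/C=O | intermediate
46 | (S)-4-benzyl-3-propanoyloxazolidin-2-one | CCC(=O)N1[C@@H](Cc2ccccc2)COC1=O | starting material
47 | acetaldehyde | CC=O | starting material
48 | dibutylboron Z enolate of 46 | C/C=C(\OB(CCCC)CCCC)N1[C@@H](Cc2ccccc2)COC1=O | intermediate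
49 | (4S)-4-benzyl-3-[(2S,3R)-3-hydroxy-2-methylbutanoyl]oxazolidin-2-one | O=C(N1[C@@H](Cc2ccccc2)COC1=O)[C@@H](C)[C@H](O)C | intermediate
50 | (2S,3R)-3-hydroxy-N-methoxy-N,2-dimethylbutanamide | CON(C)C(=O)[C@@H](C)[C@H](O)C | intermediate
51 | (2S,3R)-N-methoxy-N,2-dimethyl-3-(TESO)butanamide | CON(C)C(=O)[C@@H](C)[C@H](O[Si](CC)(CC)CC)C | intermediate
52 | (2S,3R)-2-methyl-3-(TESO)butanal | O=C[C@@H](C)[C@H](O[Si](CC)(CC)CC)C | intermediate
53 | hexa-1,5-diene-3,4-diol | C=CC(O)C(O)C=C | starting material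
54 | (2E,4E)-1,6-dibromohexa-2,4-diene | BrC/C=C/C=C/CBr | intermediate
55 | tetraethyl [(2E,4E)-hexa-2,4-diene-1,6-diyl]bis(phosphonate) | CCOP(=O)(OCC)C/C=C/C=C/CP(=O)(OCC)OCC | intermediate
56 | 1-lithio derivative of 55 | [Li]C(/C=C/C=C/CP(=O)(OCC)OCC)P(=O)(OCC)OCC | intermediate
57 | diethyl [(2E,4E,6E,8R,9R)-8-methyl-9-(TESO)deca-2,4,6-trien-1-yl]phosphonate | CCOP(=O)(OCC)C/C=C/C=C/C=C/[C@@H](C)[C@H](O[Si](CC)(CC)CC)C | intermediate
58 | diethyl [(2E,4E,6E,8R,9R)-9-hydroxy-8-methyldeca-2,4,6-trien-1-yl]phosphonate | CCOP(=O)(OCC)C/C=C/C=C/C=C/[C@@H](C)[C@H](O)C | intermediate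
59 | C,O-dilithio derivative of 58 | [Li]C(/C=C/C=C/C=C/[C@@H](C)[C@H](O[Li])C)P(=O)(OCC)OCC | intermediate
60 | allyl (2S,3R,5S,9S,11S,13R,14R,15R,16E,18E,20E,22E,24E,26R,27R)-3,5,9,11,13,15-hexakis(TBSO)-2-ethyl-27-hydroxy-14,26-dimethyloctacosa-16,18,20,22,24-pentaenoate | C=CCOC(=O)[C@@H](CC)[C@H](O[Si](C)(C)C(C)(C)C)C[C@@H](O[Si](C)(C)C(C)(C)C)CCC[C@H](O[Si](C)(C)C(C)(C)C)C[C@H](O[Si](C)(C)C(C)(C)C)C[C@@H](O[Si](C)(C)C(C)(C)C)[C@@H](C)[C@H](O[Si](C)(C)C(C)(C)C)/C=C/C=C/C=C/C=C/C=C/[C@@H](C)[C@H](O)C | intermediate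
61 | (2S,3R,5S,9S,11S,13R,14R,15R,16E,18E,20E,22E,24E,26R,27R)-3,5,9,11,13,15-hexakis(TBSO)-2-ethyl-27-hydroxy-14,26-dimethyloctacosa-16,18,20,22,24-pentaenoic acid | OC(=O)[C@@H](CC)[C@H](O[Si](C)(C)C(C)(C)C)C[C@@H](O[Si](C)(C)C(C)(C)C)CCC[C@H](O[Si](C)(C)C(C)(C)C)C[C@H](O[Si](C)(C)C(C)(C)C)C[C@@H](O[Si](C)(C)C(C)(C)C)[C@@H](C)[C@H](O[Si](C)(C)C(C)(C)C)/C=C/C=C/C=C/C=C/C=C/[C@@H](C)[C@H](O)C | intermediate
62 | mixed anhydride of 61 with 2,4,6-trichlorobenzoic acid | O=C(OC(=O)c1c(Cl)cc(Cl)cc1Cl)[C@@H](CC)[C@H](O[Si](C)(C)C(C)(C)C)C[C@@H](O[Si](C)(C)C(C)(C)C)CCC[C@H](O[Si](C)(C)C(C)(C)C)C[C@H](O[Si](C)(C)C(C)(C)C)C[C@@H](O[Si](C)(C)C(C)(C)C)[C@@H](C)[C@H](O[Si](C)(C)C(C)(C)C)/C=C/C=C/C=C/C=C/C=C/[C@@H](C)[C@H](O)C | intermediate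
63 | 3,5,9,11,13,15-hexakis-O-(tert-butyldimethylsilyl) derivative of 64 | O=C1[C@@H](CC)[C@H](O[Si](C)(C)C(C)(C)C)C[C@@H](O[Si](C)(C)C(C)(C)C)CCC[C@H](O[Si](C)(C)C(C)(C)C)C[C@H](O[Si](C)(C)C(C)(C)C)C[C@@H](O[Si](C)(C)C(C)(C)C)[C@@H](C)[C@H](O[Si](C)(C)C(C)(C)C)/C=C/C=C/C=C/C=C/C=C/[C@@H](C)[C@@H](C)O1 | intermediate
64 | (3S,4R,6S,10S,12S,14R,15R,16R,17E,19E,21E,23E,25E,27R,28R)-3-ethyl-4,6,10,12,14,16-hexahydroxy-15,27,28-trimethyl-1-oxacyclooctacosa-17,19,21,23,25-pentaen-2-one | CC[C@@H]1C(=O)O[C@H](C)[C@H](C)/C=C/C=C/C=C/C=C/C=C/[C@@H](O)[C@H](C)[C@H](O)C[C@@H](O)C[C@@H](O)CCC[C@H](O)C[C@H]1O | target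

## Step count and least certain steps

Total: 40 steps. Longest linear sequence: 22 steps from (S)-epichlorohydrin 16 (steps 10–14, 16–28, 37–40); the branch through the key step is 21 steps from enone 1.

**Step 4 (key step).** The most likely failure is loss of facial or endo selectivity, because a conjugated aldehyde is less electrophilic and binds the catalyst less firmly than a saturated one. Enal 8 may also react as an oxadiene with the electron-rich diene, and C14 may epimerise during the acid treatment. Fallback (sets out from 5 and 8, returns at 11): the cycloaddition is run with the achiral Lewis acid Eu(fod)3, tris(6,6,7,7,8,8,8-heptafluoro-2,2-dimethyloctane-3,5-dionato)europium (trivalent europium), which should also react endo and give the cis series as a racemate. The flask then holds 9 with its mirror image, ent-cycloadduct F1, and after acid 10 with ent-pyranone F2. Luche reduction as in step 5 gives 11 with ent-glycal alcohol F3. Lipase-catalysed acylation (Burkholderia cepacia lipase, vinyl acetate, t-BuOMe) is expected, by the usual rule for secondary carbinols, to acetylate the 4R alcohol to glycal acetate F4 and leave F3. After separation, K2CO3 in methanol converts F4 into 11. Enantiocontrol then comes from a resolution instead of from the catalyst.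

**Step 8.** The most likely failures are loss of the primary allylic silyl ether under the Lewis acid, ionisation of the freshly released allylic C15 carbinol, or stalling at the cyclic thioglycoside so that the ring does not open. Fallback (sets out from 13, returns at 15): the lactol is oxidised (TEMPO, PhI(OAc)2, CH2Cl2) to δ-lactone F5. The ring is opened by aminolysis (MeNH(OMe)·HCl, AlMe3) to hydroxy Weinreb amide F6. The C15 hydroxyl is silylated (t-BuMe2SiOTf, 2,6-lutidine) to tris-silyl Weinreb amide F7, which is reduced (i-Bu2AlH, −78 °C) to tris-silyl aldehyde F8. Thioacetalisation of this simple aldehyde with propane-1,3-dithiol and MgBr2·OEt2 gives 15. The ring is thus opened by a nucleophile at the acyl carbon, and no Lewis acid meets a free allylic alcohol.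

**Step 20.** The most likely failures are slow epoxide opening by the hindered tertiary carbanion, metalation at the allylic C18 ether position in competition with dithiane deprotonation, or protonation of the anion before it reacts. Fallback (sets out from 15 and 34, returns at 38): the C10–C11 bond is made by an aldol reaction with the polarity reversed. Dithiane 15 is hydrolysed (MeI, CaCO3, aqueous MeCN) to tris-silyl aldehyde F8. Epoxide 34 is opened with LiEt3BH to secondary alcohol F9, oxidised with Dess–Martin periodinane to methyl ketone F10 and converted (LiN(i-Pr)2, Me3SiCl, −78 °C) into enol silane F11. Mukaiyama aldol addition of F11 to F8 (BF3·OEt2, CH2Cl2, −78 °C) should give the C11 carbinol with the 11,13-anti relationship by 1,3-induction from the β-silyloxy aldehyde, i.e. hydroxy ketone F12. Narasaka–Prasad reduction of F12, now directed by O11, gives the 9,11-syn diol 38.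

**Step 37.** The most likely failures are incomplete E selectivity at C18=C19, low reactivity of the aggregated dianion 59, and base-induced epimerisation or elimination at C2/C3 of the ester during a slow reaction. Fallback (sets out from 45, 55 and 52, returns at 60): the order of the two olefinations is reversed, so that the advanced enal meets only a simple monoanion. Enal 45 is treated with an excess of lithiated 55 to give tetraenyl phosphonate F13. Its anion (LiN(SiMe3)2, −78 °C) is then combined with an excess of the small aldehyde 52 to give silyl-protected pentaene F14, in which the last double bond formed is C24=C25. PPTS in methanol removes the triethylsilyl group and gives 60. A minor Z isomer at either new alkene can be equilibrated with a trace of iodine in diffuse light before step 38.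

## Further compounds

F1 | step 4 | (2S,3R,6S)-2-[(E)-3-(TBSO)prop-1-en-1-yl]-6-methoxy-3-methyl-4-(trimethylsilyloxy)-3,6-dihydro-2H-pyran (enantiomer of 9) | CO[C@@H]1C=C(O[Si](C)(C)C)[C@H](C)[C@H](/C=C/CO[Si](C)(C)C(C)(C)C)O1
F2 | step 4 | (2S,3R)-2-[(E)-3-(TBSO)prop-1-en-1-yl]-3-methyl-2,3-dihydro-4H-pyran-4-one (enantiomer of 10) | C[C@@H]1[C@H](/C=C/CO[Si](C)(C)C(C)(C)C)OC=CC1=O
F3 | step 4 | (2S,3S,4S)-2-[(E)-3-(TBSO)prop-1-en-1-yl]-3-methyl-3,4-dihydro-2H-pyran-4-ol (enantiomer of 11) | C[C@@H]1[C@H](/C=C/CO[Si](C)(C)C(C)(C)C)OC=C[C@@H]1O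
F4 | step 4 | (2R,3S,4R)-2-[(E)-3-(TBSO)prop-1-en-1-yl]-3-methyl-3,4-dihydro-2H-pyran-4-yl acetate | C[C@H]1[C@@H](/C=C/CO[Si](C)(C)C(C)(C)C)OC=C[C@H]1OC(C)=O
F5 | step 8 | (4R,5S,6R)-4-(TBSO)-6-[(E)-3-(TBSO)prop-1-en-1-yl]-5-methyltetrahydro-2H-pyran-2-one | C[C@H]1[C@@H](/C=C/CO[Si](C)(C)C(C)(C)C)OC(=O)C[C@H]1O[Si](C)(C)C(C)(C)C
F6 | step 8 | (3R,4S,5R,6E)-3,8-bis(TBSO)-5-hydroxy-N-methoxy-N,4-dimethyloct-6-enamide | CON(C)C(=O)C[C@@H](O[Si](C)(C)C(C)(C)C)[C@@H](C)[C@H](O)/C=C/CO[Si](C)(C)C(C)(C)C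
F7 | step 8 | (3R,4R,5R,6E)-3,5,8-tris(TBSO)-N-methoxy-N,4-dimethyloct-6-enamide | CON(C)C(=O)C[C@@H](O[Si](C)(C)C(C)(C)C)[C@@H](C)[C@H](O[Si](C)(C)C(C)(C)C)/C=C/CO[Si](C)(C)C(C)(C)C
F8 | step 8 | (3R,4R,5R,6E)-3,5,8-tris(TBSO)-4-methyloct-6-enal | O=CC[C@@H](O[Si](C)(C)C(C)(C)C)[C@@H](C)[C@H](O[Si](C)(C)C(C)(C)C)/C=C/CO[Si](C)(C)C(C)(C)C
F9 | step 20 | (2R,6S,8R,9R)-6,8-bis(TBSO)-9-ethyl-10-(TESO)decan-2-ol | CC[Si](CC)(CC)OC[C@@H](CC)[C@H](O[Si](C)(C)C(C)(C)C)C[C@@H](O[Si](C)(C)C(C)(C)C)CCC[C@H](O)C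
F10 | step 20 | (6S,8R,9R)-6,8-bis(TBSO)-9-ethyl-10-(TESO)decan-2-one | CC[Si](CC)(CC)OC[C@@H](CC)[C@H](O[Si](C)(C)C(C)(C)C)C[C@@H](O[Si](C)(C)C(C)(C)C)CCCC(C)=O
F11 | step 20 | (6S,8R,9R)-6,8-bis(TBSO)-9-ethyl-10-(TESO)-2-(trimethylsilyloxy)dec-1-ene | CC[Si](CC)(CC)OC[C@@H](CC)[C@H](O[Si](C)(C)C(C)(C)C)C[C@@H](O[Si](C)(C)C(C)(C)C)CCCC(=C)O[Si](C)(C)C
F12 | step 20 | (2R,3R,5S,11R,13R,14R,15R,16E)-3,5,13,15,18-pentakis(TBSO)-2-ethyl-11-hydroxy-14-methyl-1-(TESO)octadec-16-en-9-one | CC[Si](CC)(CC)OC[C@@H](CC)[C@H](O[Si](C)(C)C(C)(C)C)C[C@@H](O[Si](C)(C)C(C)(C)C)CCCC(=O)C[C@H](O)C[C@@H](O[Si](C)(C)C(C)(C)C)[C@@H](C)[C@H](O[Si](C)(C)C(C)(C)C)/C=C/CO[Si](C)(C)C(C)(C)C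
F13 | step 37 | allyl (2S,3R,5S,9S,11S,13R,14R,15R,16E,18E,20E,22E)-3,5,9,11,13,15-hexakis(TBSO)-24-(diethoxyphosphoryl)-2-ethyl-14-methyltetracosa-16,18,20,22-tetraenoate | C=CCOC(=O)[C@@H](CC)[C@H](O[Si](C)(C)C(C)(C)C)C[C@@H](O[Si](C)(C)C(C)(C)C)CCC[C@H](O[Si](C)(C)C(C)(C)C)C[C@H](O[Si](C)(C)C(C)(C)C)C[C@@H](O[Si](C)(C)C(C)(C)C)[C@@H](C)[C@H](O[Si](C)(C)C(C)(C)C)/C=C/C=C/C=C/C=C/CP(=O)(OCC)OCC
F14 | step 37 | 27-O-triethylsilyl ether of 60 | C=CCOC(=O)[C@@H](CC)[C@H](O[Si](C)(C)C(C)(C)C)C[C@@H](O[Si](C)(C)C(C)(C)C)CCC[C@H](O[Si](C)(C)C(C)(C)C)C[C@H](O[Si](C)(C)C(C)(C)C)C[C@@H](O[Si](C)(C)C(C)(C)C)[C@@H](C)[C@H](O[Si](C)(C)C(C)(C)C)/C=C/C=C/C=C/C=C/C=C/[C@@H](C)[C@H](O[Si](CC)(CC)CC)C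
A1 | alternative 1 | protected C1–C13 5,9-diketone | CC(C)(C)[Si](c1ccccc1)(c1ccccc1)OC[C@@H](CC)[C@H](O[Si](CC)(CC)CC)CC(=O)CCCC(=O)C[C@H](OCc1ccc(OC)cc1)CCO[Si](C)(C)C(C)(C)C
A2 | alternative 1 | 1,3-diketone precursor of A1 | CC(C)(C)[Si](c1ccccc1)(c1ccccc1)OC[C@@H](CC)[C@H](O[Si](CC)(CC)CC)CC(=O)CC(=O)C[C@H](OCc1ccc(OC)cc1)CCO[Si](C)(C)C(C)(C)C
A3 | alternative 1 | ethene | C=C
A4 | alternative 2 | macrolide with free C3 hydroxyl and five TBS ethers | CC[C@@H]1C(=O)O[C@H](C)[C@H](C)/C=C/C=C/C=C/C=C/C=C/[C@@H](O[Si](C)(C)C(C)(C)C)[C@H](C)[C@H](O[Si](C)(C)C(C)(C)C)C[C@@H](O[Si](C)(C)C(C)(C)C)C[C@@H](O[Si](C)(C)C(C)(C)C)CCC[C@H](O[Si](C)(C)C(C)(C)C)C[C@H]1O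
A5 | alternative 2 | seco C3 aldehyde carrying the O27 2-bromobutanoate | O=CC[C@@H](O[Si](C)(C)C(C)(C)C)CCC[C@H](O[Si](C)(C)C(C)(C)C)C[C@H](O[Si](C)(C)C(C)(C)C)C[C@@H](O[Si](C)(C)C(C)(C)C)[C@@H](C)[C@H](O[Si](C)(C)C(C)(C)C)/C=C/C=C/C=C/C=C/C=C/[C@@H](C)[C@@H](C)OC(=O)C(Br)CC
A6 | alternative 3 | macrolide with free C15 hydroxyl and five TBS ethers | CC[C@@H]1C(=O)O[C@H](C)[C@H](C)/C=C/C=C/C=C/C=C/C=C/[C@@H](O)[C@H](C)[C@H](O[Si](C)(C)C(C)(C)C)C[C@@H](O[Si](C)(C)C(C)(C)C)C[C@@H](O[Si](C)(C)C(C)(C)C)CCC[C@H](O[Si](C)(C)C(C)(C)C)C[C@H]1O[Si](C)(C)C(C)(C)C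
A7 | alternative 3 | seco C15 aldehyde with C16 pentaenyl iodide terminus | I/C=C/C=C/C=C/C=C/C=C/[C@@H](C)[C@@H](C)OC(=O)[C@@H](CC)[C@H](O[Si](C)(C)C(C)(C)C)C[C@@H](O[Si](C)(C)C(C)(C)C)CCC[C@H](O[Si](C)(C)C(C)(C)C)C[C@H](O[Si](C)(C)C(C)(C)C)C[C@@H](O[Si](C)(C)C(C)(C)C)[C@@H](C)C=O
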